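**Plan**
- The three O‑protecting groups are removed last; ring A (C1 propanoyl, C2 OH, C3 CH3, C4 OH, C5 bridging CH2, C6 OH) is then cut at C5–C6 and C1–C2.
- C1 and C6 are the two alkyne carbons of a β‑alkoxy ynone; C2–C5, with their alternating O, C, O, C substituents, are the silylated dienol form of an α‑methyl β‑keto ester whose C5 already carries the CH2–ring B unit.
- The keto ester is cut at the CH2–CH2 bond beside ring B: γ‑alkylation of the dianion of methyl 2‑methyl‑3‑oxobutanoate with a ring B benzylic bromide.
- Forward: ring B is elaborated from 2,4,6‑trihydroxytoluene (acylation, para O‑methylation, formylation, benzylation, reduction, bromination), the chain is attached, all carbonyls are silylated, and ring A is closed last by a [4+2] benzannulation; BCl3 then frees the phenols.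
- Stereochemistry: the target has no stereocentre; sp3 centres and enol geometries that appear on the way are transient and are erased on aromatisation.

Key step: step 11

Assumption: the alkynyl ether is carried as an isopropyl ether (cleaved by BCl3 without carbonyl assistance and in preference to a methyl ether) and the ring B ketone passes through the annulation as its trimethylsilyl enol ether; configurations of 4, 9, 12, 18, 21 and the double‑bond geometries of 20–22 are uncontrolled and irrelevant.

**Route**

Step 1
Reactants: 1 2,4,6-trihydroxytoluene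
Product: 2 1-(2,4,6-trihydroxy-3-methylphenyl)propan-1-one
Conditions: EtCOCl, AlCl3, PhNO2/CH2Cl2, 0 → 40 °C; aq HCl
Reagents that add atoms: propanoyl chloride (CCC(=O)Cl)
Why: Friedel–Crafts C‑acylation of the phloroglucinol nucleus; the two free ring positions of 1 are equivalent and the first acyl group deactivates the ring against a second acylation.

Step 2
Reactants: 2 1-(2,4,6-trihydroxy-3-methylphenyl)propan-1-one
Product: 3 1-(2,6-dihydroxy-4-methoxy-3-methylphenyl)propan-1-one
Conditions: Me2SO4 (1.0 equiv), K2CO3 (1.0 equiv), acetone, 20 °C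
Reagents that add atoms: dimethyl sulfate (COS(=O)(=O)OC)
Why: Williamson etherification; the hydroxyl para to the ketone is the most acidic, whereas the two ortho hydroxyls are tied up in hydrogen bonding to the carbonyl, so one equivalent of base and reagent should methylate the para oxygen first.

Step 3
Reactants: 3 1-(2,6-dihydroxy-4-methoxy-3-methylphenyl)propan-1-one
Product: 5 2,4-dihydroxy-6-methoxy-5-methyl-3-propanoylbenzaldehyde, via α-chloro ether 4 (not isolated)
Conditions: Cl2CHOMe, TiCl4, CH2Cl2, −10 → 20 °C; then 1 M HCl
Reagents that add atoms: dichloromethyl methyl ether (COC(Cl)Cl); water (O)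
Why: Rieche formylation; TiCl4 binds the phenol/ketone chelate and directs the electrophile to the only unsubstituted ring position, and aqueous work‑up hydrolyses the α‑chloro ether to the aldehyde.

Step 4
Reactants: 5 2,4-dihydroxy-6-methoxy-5-methyl-3-propanoylbenzaldehyde
Product: 6 2,4-bis(benzyloxy)-6-methoxy-5-methyl-3-propanoylbenzaldehyde
Conditions: BnBr, K2CO3, n-Bu4NI (cat.), DMF, 60 °C
Reagents that add atoms: benzyl bromide (BrCc1ccccc1)
Why: Williamson O‑benzylation in a dipolar aprotic solvent, which favours O‑ over C‑alkylation of the phenoxides; both chelated hydroxyls should react on warming with excess reagent.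

Step 5
Reactants: 6 2,4-bis(benzyloxy)-6-methoxy-5-methyl-3-propanoylbenzaldehyde
Product: 7 1-[2,6-bis(benzyloxy)-3-(hydroxymethyl)-4-methoxy-5-methylphenyl]propan-1-one
Conditions: NaBH4 (0.5 equiv), THF/MeOH, −20 °C; aq NH4Cl
Reagents that add atoms: none
Why: Chemoselective borohydride reduction; the aldehyde is far more electrophilic than the di‑ortho‑substituted aryl ethyl ketone, which should remain untouched at low temperature with a limited hydride charge.

Step 6
Reactants: 7 1-[2,6-bis(benzyloxy)-3-(hydroxymethyl)-4-methoxy-5-methylphenyl]propan-1-one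
Product: 8 1-[2,6-bis(benzyloxy)-3-(bromomethyl)-4-methoxy-5-methylphenyl]propan-1-one
Conditions: PBr3 (0.4 equiv), CH2Cl2, 0 °C
Reagents that add atoms: phosphorus tribromide (BrP(Br)Br)
Why: Bromination of an electron‑rich benzylic alcohol through its phosphite ester (nucleophilic substitution at an activated benzylic carbon); ketone and ethers are inert, and the bromide is used without storage.

Step 7
Reactants: 8 1-[2,6-bis(benzyloxy)-3-(bromomethyl)-4-methoxy-5-methylphenyl]propan-1-one; 9 methyl 2-methyl-3-oxobutanoate
Product: 12 methyl 5-[2,4-bis(benzyloxy)-6-methoxy-5-methyl-3-propanoylphenyl]-2-methyl-3-oxopentanoate, via sodium enolate 10 (not isolated), via dianion 11 (not isolated)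
Conditions: 9 (1.6 equiv), NaH, THF, 0 °C; n-BuLi, 0 °C; then 8, −78 → 0 °C; 1 M HCl
Reagents that add atoms: none
Why: Weiler dianion γ‑alkylation; the terminal carbanion of 11 is its most nucleophilic site and SN2 displacement at the activated benzylic bromide at −78 °C should outrun proton transfer from, or addition to, the shielded ring B ketone, the excess of dianion covering any enolisation.

Step 8
Reactants: 13 trichloroethylene
Product: 15 (E)-1,2-dichloro-1-(propan-2-yloxy)ethene, via dichloroacetylene 14 (not isolated)
Conditions: i-PrOH, KH, THF, 0 °C; then 13, −50 → 20 °C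
Reagents that add atoms: propan-2-ol (CC(C)O)
Why: Alkoxide‑induced dehydrochlorination of trichloroethylene to dichloroacetylene followed by anti addition of isopropoxide, the standard entry to 1,2‑dichlorovinyl ethers.

Step 9
Reactants: 15 (E)-1,2-dichloro-1-(propan-2-yloxy)ethene
Product: 19 1-(propan-2-yloxy)pent-1-yn-3-one, via chloroalkynyl ether 16 (not isolated), via lithium acetylide 17 (not isolated), via lithium hemiaminal 18 (not isolated)
Conditions: n-BuLi (2.2 equiv), THF, −78 → −40 °C; EtC(O)N(OMe)Me, −78 → −20 °C; AcOH, −78 °C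
Reagents that add atoms: N-methoxy-N-methylpropanamide (CCC(=O)N(C)OC)
Why: n‑BuLi effects elimination and then chlorine–lithium exchange to the lithium alkoxyacetylide, whose acylation by the Weinreb amide stops at the chelated tetrahedral adduct and releases the ynone only on the cold acidic quench (Weinreb ketone synthesis).

Step 10
Reactants: 12 methyl 5-[2,4-bis(benzyloxy)-6-methoxy-5-methyl-3-propanoylphenyl]-2-methyl-3-oxopentanoate
Product: 20 1-methoxy-2-methyl-5-{2,4-bis(benzyloxy)-6-methoxy-5-methyl-3-[1-(trimethylsilyloxy)prop-1-en-1-yl]phenyl}-1,3-bis(trimethylsilyloxy)penta-1,3-diene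
Conditions: TMSOTf (3.5 equiv), Et3N (5 equiv), Et2O, 0 → 20 °C; ammonium salt layer removed under argon, used crude
Reagents that add atoms: trimethylsilyl trifluoromethanesulfonate (C[Si](C)(C)OS(=O)(=O)C(F)(F)F)
Why: Soft enolisation/O‑silylation with TMSOTf and Et3N converts the β‑keto ester into the 1‑methoxy‑1,3‑bis(silyloxy)diene (ketone oxygen first, then the ester oxygen with loss of a C4 proton) and at the same time masks the ring B ketone as its silyl enol ether.

Step 11
Reactants: 20 1-methoxy-2-methyl-5-{2,4-bis(benzyloxy)-6-methoxy-5-methyl-3-[1-(trimethylsilyloxy)prop-1-en-1-yl]phenyl}-1,3-bis(trimethylsilyloxy)penta-1,3-diene; 19 1-(propan-2-yloxy)pent-1-yn-3-one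
Product: 23 1-[3-{[2,4-bis(benzyloxy)-6-methoxy-5-methyl-3-propanoylphenyl]methyl}-4,6-dihydroxy-5-methyl-2-(propan-2-yloxy)phenyl]propan-1-one, via cyclohexadiene adduct 21 (not isolated), via aryl silyl ether 22 (not isolated)
Conditions: 19 (1.1 equiv), TMSOTf (0.2 equiv), CH2Cl2, −78 → 0 °C; then 1 M HCl, THF, 20 °C
Reagents that add atoms: none
Why: Proposed new method: TMSOTf silylates the carbonyl oxygen of 19 and makes its alkoxy‑bearing β‑carbon an oxocarbenium‑type centre, which is attacked by the terminal diene carbon of 20 (future C5) to form C5–C6; the resulting allenyl silyl ether then collapses through its central carbon (future C1) onto the silyloxy‑stabilised cation at the former ketene acetal carbon (future C2) to form C1–C2, so ring A closes as a six‑membered carbocycle by a polar, asynchronous [4+2] cycloaddition (Mukaiyama–Michael addition followed by Claisen‑type C‑acylation in the stepwise limit). Adduct 21 then loses methoxytrimethylsilane from C2 and a proton from C5 to give the arene, and dilute acid removes the remaining silyl groups and returns the ring B ketone. The closest known reaction type is the Diels–Alder aromatisation of 1‑alkoxy‑1,3‑bis(silyloxy)buta‑1,3‑dienes with acetylenic esters and ketones, together with the Lewis‑acid‑mediated annulations of the same dienes with β‑alkoxy enones; a β‑alkoxy ynone as the two‑carbon partner and a diene substituted at every carbon have not been shown. No stereocentre is formed in 23, the two sp3 centres of 21 being erased on aromatisation. The step needs regioselectivity (C5 to the alkoxy carbon, C2 to the acyl‑bearing carbon), secured by pairing the most nucleophilic diene terminus with the most electrophilic alkyne carbon and by the methyl group on the internal diene carbon, which makes attack through that carbon unproductive. It also needs chemoselectivity over the ring B silyl enol ether, secured by the far higher nucleophilicity of the ketene‑acetal‑type diene.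

Step 12
Reactants: 23 1-[3-{[2,4-bis(benzyloxy)-6-methoxy-5-methyl-3-propanoylphenyl]methyl}-4,6-dihydroxy-5-methyl-2-(propan-2-yloxy)phenyl]propan-1-one
Product: 24 1-[3-{[2,4-dihydroxy-6-methoxy-5-methyl-3-propanoylphenyl]methyl}-2,4,6-trihydroxy-5-methylphenyl]propan-1-one
Conditions: BCl3 (6 equiv), C6HMe5 (4 equiv), CH2Cl2, −78 → 0 °C; MeOH, then H2O
Reagents that add atoms: none
Why: Lewis‑acid ether cleavage; BCl3 removes secondary isopropyl and benzyl aryl ethers at or below 0 °C (pentamethylbenzene traps the benzyl cations), whereas the ring B methyl ether, which has no ortho carbonyl to chelate boron, should not be attacked under these conditions.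

**Compound list**

1 | 2,4,6-trihydroxytoluene | Cc1c(O)cc(O)cc1O | starting material
2 | 1-(2,4,6-trihydroxy-3-methylphenyl)propan-1-one | CCC(=O)c1c(O)cc(O)c(C)c1O | intermediate
3 | 1-(2,6-dihydroxy-4-methoxy-3-methylphenyl)propan-1-one | CCC(=O)c1c(O)cc(OC)c(C)c1O | intermediate
4 | 1-{3-[chloro(methoxy)methyl]-2,6-dihydroxy-4-methoxy-5-methylphenyl}propan-1-one (racemic) | CCC(=O)c1c(O)c(C(Cl)OC)c(OC)c(C)c1O | intermediate (not isolated)
5 | 2,4-dihydroxy-6-methoxy-5-methyl-3-propanoylbenzaldehyde | CCC(=O)c1c(O)c(C=O)c(OC)c(C)c1O | intermediate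
6 | 2,4-bis(benzyloxy)-6-methoxy-5-methyl-3-propanoylbenzaldehyde | CCC(=O)c1c(OCc2ccccc2)c(C=O)c(OC)c(C)c1OCc1ccccc1 | intermediate
7 | 1-[2,6-bis(benzyloxy)-3-(hydroxymethyl)-4-methoxy-5-methylphenyl]propan-1-one | CCC(=O)c1c(OCc2ccccc2)c(CO)c(OC)c(C)c1OCc1ccccc1 | intermediate
8 | 1-[2,6-bis(benzyloxy)-3-(bromomethyl)-4-methoxy-5-methylphenyl]propan-1-one | CCC(=O)c1c(OCc2ccccc2)c(CBr)c(OC)c(C)c1OCc1ccccc1 | intermediate
9 | methyl 2-methyl-3-oxobutanoate (racemic) | COC(=O)C(C)C(C)=O | starting material
10 | sodium enolate of 9 | COC(=O)C(C)=C(C)[O-].[Na+] | intermediate (not isolated)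
11 | sodium lithium dianion of 9 | COC([O-])=C(C)C(=C)[O-].[Na+].[Li+] | intermediate (not isolated)
12 | methyl 5-[2,4-bis(benzyloxy)-6-methoxy-5-methyl-3-propanoylphenyl]-2-methyl-3-oxopentanoate (racemic at C2) | COC(=O)C(C)C(=O)CCc1c(OCc2ccccc2)c(C(=O)CC)c(OCc2ccccc2)c(C)c1OC | intermediate
13 | trichloroethylene | ClC=C(Cl)Cl | starting material
14 | dichloroacetylene | ClC#CCl | intermediate (not isolated)
15 | (E)-1,2-dichloro-1-(propan-2-yloxy)ethene | CC(C)O/C(Cl)=C\Cl | intermediate
16 | 1-chloro-2-(propan-2-yloxy)ethyne | CC(C)OC#CCl | intermediate (not isolated)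
17 | [(propan-2-yloxy)ethynyl]lithium | CC(C)OC#C[Li] | intermediate (not isolated)
18 | lithium 3-[methoxy(methyl)amino]-1-(propan-2-yloxy)pent-1-yn-3-olate (racemic) | CCC([O-])(C#COC(C)C)N(C)OC.[Li+] | intermediate (not isolated)
19 | 1-(propan-2-yloxy)pent-1-yn-3-one | CCC(=O)C#COC(C)C | intermediate
20 | 1-methoxy-2-methyl-5-{2,4-bis(benzyloxy)-6-methoxy-5-methyl-3-[1-(trimethylsilyloxy)prop-1-en-1-yl]phenyl}-1,3-bis(trimethylsilyloxy)penta-1,3-diene (geometries not fixed) | COC(O[Si](C)(C)C)=C(C)C(O[Si](C)(C)C)=CCc1c(OCc2ccccc2)c(C(O[Si](C)(C)C)=CC)c(OCc2ccccc2)c(C)c1OC | intermediate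
21 | 1-[3-({2,4-bis(benzyloxy)-6-methoxy-5-methyl-3-[1-(trimethylsilyloxy)prop-1-en-1-yl]phenyl}methyl)-6-methoxy-5-methyl-2-(propan-2-yloxy)-4,6-bis(trimethylsilyloxy)cyclohexa-1,4-dien-1-yl]propan-1-one (mixture of stereoisomers) | CCC(=O)C1=C(OC(C)C)C(Cc2c(OCc3ccccc3)c(C(O[Si](C)(C)C)=CC)c(OCc3ccccc3)c(C)c2OC)C(O[Si](C)(C)C)=C(C)C1(OC)O[Si](C)(C)C | intermediate (not isolated)
22 | 1-[3-({2,4-bis(benzyloxy)-6-methoxy-5-methyl-3-[1-(trimethylsilyloxy)prop-1-en-1-yl]phenyl}methyl)-6-hydroxy-5-methyl-2-(propan-2-yloxy)-4-(trimethylsilyloxy)phenyl]propan-1-one | CCC(=O)c1c(O)c(C)c(O[Si](C)(C)C)c(Cc2c(OCc3ccccc3)c(C(O[Si](C)(C)C)=CC)c(OCc3ccccc3)c(C)c2OC)c1OC(C)C | intermediate (not isolated)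
23 | 1-[3-{[2,4-bis(benzyloxy)-6-methoxy-5-methyl-3-propanoylphenyl]methyl}-4,6-dihydroxy-5-methyl-2-(propan-2-yloxy)phenyl]propan-1-one | CCC(=O)c1c(O)c(C)c(O)c(Cc2c(OCc3ccccc3)c(C(=O)CC)c(OCc3ccccc3)c(C)c2OC)c1OC(C)C | intermediate
24 | 1-[3-{[2,4-dihydroxy-6-methoxy-5-methyl-3-propanoylphenyl]methyl}-2,4,6-trihydroxy-5-methylphenyl]propan-1-one | CCC(=O)c1c(O)c(C)c(O)c(Cc2c(O)c(C(=O)CC)c(O)c(C)c2OC)c1O | target

**Step count and risks**

Total steps: 12. Longest linear sequence: 10 (steps 1–7, 10, 11, 12); the ynone branch (steps 8, 9) joins at step 11.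

Steps most likely to fail:

1. Step 11. The activated ynone may be attacked at its carbonyl carbon instead of the alkoxy carbon, or the sequence may stall after the first C–C bond and the open‑chain adduct may close through oxygen to a γ‑pyrone; protodesilylation of the diene before it reacts is a further loss channel. Fallback (known chemistry, sets out from 7 and 2, returns at 24): the C5–CH2 bond would be made by Friedel–Crafts benzylation, the standard way to methylene‑bridged acylphloroglucinols. Benzylic alcohol 7 is ionised with catalytic BF3·OEt2 in CH2Cl2 at −20 to 0 °C in the presence of ketone 2, whose single free ring position should be attacked by the trialkoxybenzyl cation to give 1-[3-{[2,4-bis(benzyloxy)-6-methoxy-5-methyl-3-propanoylphenyl]methyl}-2,4,6-trihydroxy-5-methylphenyl]propan-1-one F1. Hydrogenolysis (H2, 10% Pd/C, EtOAc) then removes both benzyl groups and gives target 24.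

2. Step 7. Proton transfer from the ring B ethyl ketone to the strongly basic dianion may compete with substitution, after which the ketone enolate can be alkylated by a second molecule of bromide. Fallback (sets out from 9 and 8, returns at 12): the basic dianion is replaced by a neutral silyl nucleophile. Keto ester 9 is converted with TMSOTf and Et3N into 1-methoxy-2-methyl-1,3-bis(trimethylsilyloxy)buta-1,3-diene F2, and bromide 8 is ionised with ZnBr2 in CH2Cl2 at −20 to 20 °C. The terminal carbon of F2 should capture the benzylic cation in an SN1‑type Lewis‑acid alkylation of a silyl dienol ether, and aqueous work‑up gives keto ester 12.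

3. Step 2. Methylation may take place at one of the ortho hydroxyls or a second time, since the three phenols differ only in acidity and hydrogen bonding. Fallback (sets out from 2, returns at 3): selective alkylation is replaced by selective dealkylation. Ketone 2 is exhaustively methylated (excess Me2SO4, K2CO3, acetone, reflux) to 1-(2,4,6-trimethoxy-3-methylphenyl)propan-1-one F3, and the two methyl ethers flanking the ketone are then cleaved under chelation control with BBr3 (about 2.2 equiv, CH2Cl2, −78 → 0 °C), leaving the para methoxy group and giving 3.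

**Further compounds**

F1 | step 11 | 1-[3-{[2,4-bis(benzyloxy)-6-methoxy-5-methyl-3-propanoylphenyl]methyl}-2,4,6-trihydroxy-5-methylphenyl]propan-1-one | CCC(=O)c1c(O)c(C)c(O)c(Cc2c(OCc3ccccc3)c(C(=O)CC)c(OCc3ccccc3)c(C)c2OC)c1O
F2 | step 7 | 1-methoxy-2-methyl-1,3-bis(trimethylsilyloxy)buta-1,3-diene | COC(O[Si](C)(C)C)=C(C)C(=C)O[Si](C)(C)C
F3 | step 2 | 1-(2,4,6-trimethoxy-3-methylphenyl)propan-1-one | CCC(=O)c1c(OC)cc(OC)c(C)c1OC
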